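The earlier runs and the new flask were computed with constants of no real substance, noise included.

Late in the oak and ash runs the substrate is still falling, but more slowly, and the end at 8.0 h lies beyond our last reading at 6.00 h, so the earlier runs must be carried forward.

in all of them: substrate 20 mM

| charge | partner | remark | time |
|---|---|---|---|
| oak | 16 mM | run made earlier |  |
| ash | 27 mM | run made earlier |  |
| delta | 31.0 mM |  | 8.0 h |
| gamma | 41.0 mM |  | 8.0 h |
| zeta | 24.0 mM |  | 8.0 h |

| run | time / h | substrate / % | single product / % |
|---|---|---|---|
| oak | 0.333 | 76.0 | 13.1 |
| oak | 0.833 | 56.6 | 19.3 |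
| oak | 1.50 | 45.3 | 23.0 |
| oak | 2.50 | 37.8 | 26.8 |
| oak | 3.00 | 35.4 | 29.6 |
| oak | 4.00 | 32.5 | 33.3 |
| oak | 6.00 | 28.3 | 38.9 |
| ash | 0.833 | 39.7 | 22.2 |
| ash | 1.50 | 29.1 | 25.8 |
| ash | 2.50 | 21.1 | 31.6 |
| ash | 3.00 | 19.2 | 34.3 |
| ash | 4.00 | 15.7 | 38.5 |
| ash | 5.00 | 13.7 | 41.9 |
| ash | 6.00 | 11.3 | 43.5 |

(scatter of a reading: 0.3 percentage points)

- part of the substrate that has reacted at the end, delta
- part of the substrate that has reacted at the end, gamma
- part of the substrate that has reacted at the end, zeta
- what raising the concentration of partner from its lowest to its highest value here does to the part of the substrate that has reacted (changes below 5 percentage points count as none) (it rises / it falls / no change)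

- the numbers in the tables scatter with a standard deviation of 0.3 percentage points
- what has gone from substrate into another species counts as reacted, even if it can come back

The logarithmic fall of substrate per hour slows from 0.164 h⁻¹ between 1.50 h and 3.00 h to 0.0692 h⁻¹ between 4.00 h and 6.00 h in oak, and from 0.277 h⁻¹ to 0.164 h⁻¹ over the same spans in ash.

We compare the two runs through the partner leverage, the drop in the logarithm of the substrate left per mM of extra partner at one time. It reads 0.0835 mM⁻¹ at 6.00 h and 0.0661 mM⁻¹ at 4.00 h. Stepping from ash with it gives our estimate of each flask's substrate at 6.00 h. Substrate was still falling at that time in both runs, so we take this estimate as our ceiling on what is left, and our lower limits on the part reacted are 85.5 % in zeta, 91.9 % in delta and 96.5 % in gamma.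

Now we go round once more: we put that first answer back in and let each flask repeat, over the equally long last stretch, the factor it had just shown. The fall slows, so we take this as too fast, and it gives upper limits of 89.0 %, 94.6 % and 98.0 %. Even gamma's lower limit stands 7.5 percentage points above zeta's upper one, so we expect a rise.

The forecast gave 87 %, 94 % and 96.5 % for zeta, delta and gamma, inside our first two brackets and on gamma's lower edge, and its verdict on raising partner from its lowest to its highest value was that it rises, in its words “So conversion rises with partner”.

The flasks give 88.0 %, 93.9 % and 97.7 %, and on raising partner from its lowest to its highest value the part reacted shows that it rises, by 9.6 points.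

    substrate + partner → single product + by-product (k = 39.0 M⁻¹ h⁻¹)
    substrate + by-product ⇌ idle adduct, settled at all times (K = 54.0 M⁻¹)
    partner + single product ⇌ bis adduct + by-product (K = 1.40, k = 85.0 M⁻¹ h⁻¹)
    single product + by-product → side product (k = 3.80 M⁻¹ h⁻¹)

In zeta the half-life of substrate by its step with partner, 1.4 h at 0.867 h, is short against 8.0 h, yet 12.0 % of substrate still stands there at the end. Taken between zeta and gamma at the end, the leverage reads 0.0961 mM⁻¹, above the 0.0835 mM⁻¹ read earlier.

For zeta's neighbour with 96 mM of partner, the leverage puts the substrate left between a ceiling of 0.0357 % and a floor of 0.00777 %. That flask ends with 0.0099 %.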